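## Structural features

The target is an ent-labdane diterpenoid: a trans-fused decalin (ring A = C1–C5/C10, ring B = C5–C10) with an angular methyl on C10 (C20), an exocyclic methylene on C8 (C17) and, on C9, a five-carbon chain ending in an E-trisubstituted allylic alcohol (C13=C14, C15–OH). Five stereocentres are contiguous (C3, C4, C5, C10, C9); C4 and C10 are quaternary, 1,3-related through C5, and carry their methyl groups axial on the same face of ring A. C4 also bears an equatorial CH2O group (C18, tiglate) next to the equatorial C3 acetate, so ring A holds an O–C3–C4–C18–O unit with the quaternary carbon in its middle. The fragile parts are the exocyclic alkene (prone to acid-induced migration into ring B), the conjugated tiglate, the base-labile acetate and the free allylic alcohol; three hydroxyl groups must end in three different states. The real difficulty is the stereodefined quaternary C4 between two oxygen-bearing carbons, followed by the hindered C8/C9 region beside quaternary C10. The key step exploits the O–C3–C4–C18–O unit: read as a 2-isoxazoline (C3=N–O–C18) fused on the C3–C4 bond, it arises from a nitrile oxide at C3 and an isopropenyl group (C4=C18) on C5 of a ring B cyclohexanone.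

## Logic of the disconnections

30 ⇒ 29. The C15–H bond is removed, so the allylic alcohol of 30 becomes the conjugated aldehyde of 29. An aldehyde cannot be acylated, so O15 never needs a protecting group. The forward step must reduce an enal by 1,2-addition without touching an acetate, a conjugated ester or two alkenes.

29 ⇒ 28 ⇒ 26 (+ 27). The acyl C–O bonds at O3 and then O18 are cut. Both esters then come from one free 1,3-diol and two commercial acyl donors. The forward acylation must tell the primary O18 from the secondary O3.

26 ⇒ 25 ⇒ 24 ⇒ 22 + 23. The two Si–O bonds and then the C13=C14 bond are cut; 24 is the amide-level form of 25. This removes C14, C15 and the only stereoelement of the chain. The forward steps need an E-selective olefination of a methyl ketone and a reduction that stops at the aldehyde.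

22 ⇒ 21 ⇒ 20 ⇒ 19 ⇒ 17. The ketal C–O bonds, then C8=C17, then the C8–O and C9–H bonds are cut in turn, leading back to a C8=C9 alkene. The exocyclic alkene is introduced late and never meets borane. The forward steps must methylenate a hindered ketone and add boron to C8 and hydrogen to C9; the C9 configuration is the equatorial, thermodynamic one.

17 ⇒ 16 ⇒ 15 ⇒ 14. The Si–O bonds and the C3–H bond are cut, and the C3 carbonyl oxygen and O18–H are rejoined through nitrogen as the N–O bond of an isoxazoline. Keeping the heterocycle to this point means only one ketone exists when C3 is reduced. The forward steps need an N–O cleavage that spares an alkene and a ketal, and axial hydride delivery at C3.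

14 ⇒ 11 + 12 (through 13); 11 ⇒ 9 (through 10). The C9–C11 bond is cut between an sp2 and an sp3 carbon, and the enol C–O bond is traced to a ketone. The side chain leaves as a four-carbon unit with C13 masked. The forward coupling must work at an alkenyl triflate beside quaternary C10; enolisation is unambiguous because only C8 carries hydrogen.

9 ⇒ 7 (through 8). This is the key disconnection: C3–C4 and O–C18 are cut. One retro-step removes ring A, the heterocycle and the quaternary stereocentre C4, leaving a monocyclic ketone with two adjacent stereocentres. The forward step must join the dipole carbon to the internal alkene carbon, on the correct face, faster than the dipole dimerises.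

7 ⇒ 6 ⇒ 5. The C3=N bond is cut, then the C3 oxygen is removed to leave a terminal alkene. Nitrogen and oxidation level are thus added after the carbon skeleton is complete. The forward steps need anti-Markovnikov oxidation of the allyl group beside an isopropenyl group and a ketone, and aldehyde-selective oximation.

5 ⇒ 1 + 2 + 3 (through 4). The C5–C4 and C10–C1 bonds, β and α to the ketone, are cut, leaving three commercial compounds. The forward step needs catalyst control of the enone face (C5) and alkylation trans to the new substituent (C10).

## Other disconnections considered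

Alternative 1: The cut runs through ring B at C5–C10 and C8–C9. It leads from cycloadduct A1 back to the open-chain triene A2, in which a 1-silyloxy diene (C5–C8) and an (E)-3-methyl-2-enoate (C9=C10) are joined by the C1–C4 tether. Forward, thermolysis of A2 is an intramolecular Diels–Alder reaction that makes ring B as the cycloadduct ring and ring A as the tether ring.
- In its favour: four contiguous stereocentres (C5, C8, C9, C10) and both carbocycles arise in one operation. The enoate geometry becomes the cis relation of C20 and C11, and C8 arrives oxygenated.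
- Against it here: C3 and quaternary C4 must be set beforehand in an acyclic chain. A β,β-disubstituted enoate is a sluggish dienophile and the silyloxy diene is delicate. The trans fusion depends on an ester-endo transition state that is not assured with a quaternary carbon beside the diene. A1 still needs hydrogenation of C6=C7, oxidation-state changes at C8 and a four-carbon extension of the C11 ester.
- Comparison: on structure the alternative is the better plan for ring B, because C9 and the C8 oxygen come directly while the chosen route spends five steps on them. The chosen plan is better for C4, which it sets under ring constraint. On mechanism both are concerted cycloadditions, but a nitrile oxide is much more reactive toward an unactivated 1,1-disubstituted alkene than this diene/dienophile pair. On step economy the two should be about equal, since what A1 saves in ring B is spent in making A2.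

Alternative 2: No skeletal bond is cut. The C18–O bond is traced to a C18–H bond and the bicyclic core is taken from andrographolide after removal of its C19 oxygen. Forward, the O3 diethylhydrosilyl ether A4 undergoes iridium-catalysed dehydrogenative silylation (for example [Ir(cod)OMe]2, a phenanthroline ligand, norbornene as hydrogen acceptor) of the equatorial C4 methyl to give oxasilolane A3. Oxidation of the C–Si bond would then give the 3,18-diol.
- In its favour: C3, C5, C9 and C10 come from the natural product. The equatorial O3–Si–H reaches only the equatorial methyl, which is the C18 the target needs. The route should be short.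
- Against it here: the neopentyl C19 hydroxyl must be deoxygenated. The side chain must be degraded to C12 and C13–C16 rebuilt. The exocyclic alkene must be masked as a C8 ketal, because it would not survive the silylation, and re-methylenated later. The plan depends on a complex chiral-pool compound and gives neither the antipode nor ring-B analogues.
- Comparison: on structure it is the equal or the better of the chosen plan, since no ring stereocentre has to be made. On mechanism a reagent-directed C–H silylation with a defined five-membered geometry is as credible as the substrate-controlled cycloaddition. On step economy it should be the better plan. The chosen plan is preferred because it builds the skeleton from simple feedstocks and does not need C19 deoxygenation and side-chain degradation.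

Alternative 3: The cut is the C9–C10 bond, leading from acetal A5 back to the ring-A substrate A6. A6 carries an exocyclic methyl enol ether at C10 and, on C5, a chain with a Z-allylsilane (C8=C9, C17–Si). Forward, constant-current anodic oxidation of A6 (methanol, LiClO4, 2,6-lutidine) converts the enol ether into a radical cation. C9 of the allylsilane attacks it, ring B closes, silicon is lost and C8=C17 is formed.
- In its favour: one step closes ring B, sets C9 and quaternary C10, and delivers the exocyclic methylene together with the complete side chain. On this point it is better than the chosen plan, which needs a ketone, a Wittig reaction and a separate chain elaboration.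
- Against it here: A6 must already contain C3, C4 and C5, so the quaternary C4 is not solved by the key step. It also needs a stereodefined Z-allylsilane and an E-allylic ether in one chain. Several π systems of similar oxidation potential are present. The configuration at C10 depends on the cyclisation transition state. C20 emerges as a dimethyl acetal and must still be reduced to a methyl group beside an exocyclic alkene.
- Comparison: on structure the alternative handles ring B more directly and the chosen plan handles ring A and C4 more directly. On mechanism a radical-cation cyclisation is more sensitive to other oxidisable groups than a neutral dipolar cycloaddition. On step economy it should be shorter after the key step and longer before it, about equal overall at best.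

Key step: step 4

Assumptions on the chemistry:
- Labdane numbering is used for all bicyclic compounds.
- The ligand antipode in step 1 is the one that delivers the isopropenyl group to the enone face giving the 3R ketone; the sense of induction is taken to follow that of simple cyclohexenones.
- Oxime 7 is drawn as the E isomer; both geometrical isomers give the same nitrile oxide.

## Route

Step 1
Reactants: 1 2-methylcyclohex-2-en-1-one; 2 isopropenylmagnesium bromide; 3 allyl bromide
Product: 5 (2R,3R)-2-methyl-3-(prop-1-en-2-yl)-2-(prop-2-en-1-yl)cyclohexan-1-one, via magnesium enolate 4 (not isolated)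
Conditions: CuBr·SMe2 (5 mol %), 1-[2-(diphenylphosphino)ferrocenyl]ethyldicyclohexylphosphine (one antipode, 6 mol %), 2 (in 2-MeTHF), t-BuOMe, −78 °C; then 3, DMPU, −78 → 0 °C
Reagents that add atoms: isopropenylmagnesium bromide (2), C=C(C)[Mg]Br; allyl bromide (3), C=CCBr
Why: Copper-catalysed asymmetric conjugate addition of a Grignard reagent to a cyclic enone; the chiral diphosphine–copper complex selects the enone face and sets C5 (3R in 5). The magnesium enolate is then C-allylated on the face opposite the new isopropenyl group, which sets quaternary C10 (2R) with allyl trans to isopropenyl.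

Step 2
Reactants: 5 (2R,3R)-2-methyl-3-(prop-1-en-2-yl)-2-(prop-2-en-1-yl)cyclohexan-1-one
Product: 6 3-[(1R,6R)-1-methyl-2-oxo-6-(prop-1-en-2-yl)cyclohexyl]propanal
Conditions: PdCl2(PhCN)2 (10 mol %), CuCl2·2H2O (10 mol %), AgNO2 (5 mol %), O2 (1 atm), t-BuOH/MeNO2 15:1, rt
Reagents that add atoms: dioxygen, O=O
Why: Aldehyde-selective (anti-Markovnikov) Wacker-type oxidation with a nitrite co-catalyst, a reaction type established for allyl groups on quaternary carbons α to a carbonyl group. The neopentyl-like surroundings disfavour attack at the internal carbon, and neither the 1,1-disubstituted isopropenyl group nor the ketone is a substrate; no stereocentre is touched.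

Step 3
Reactants: 6 3-[(1R,6R)-1-methyl-2-oxo-6-(prop-1-en-2-yl)cyclohexyl]propanal
Product: 7 (E)-3-[(1R,6R)-1-methyl-2-oxo-6-(prop-1-en-2-yl)cyclohexyl]propanal oxime (ring B keto oxime with C5 isopropenyl)
Conditions: NH2OH·HCl (1.1 equiv), NaOAc, EtOH/H2O, 0 °C → rt
Reagents that add atoms: hydroxylamine hydrochloride, NO.Cl
Why: Oxime condensation; the aldehyde reacts far faster than the α-quaternary ketone, so a slight excess of reagent should be selective. Near-neutral buffering avoids the intramolecular aldol reaction of the 1,5-keto aldehyde.

Step 4
Reactants: 7 (E)-3-[(1R,6R)-1-methyl-2-oxo-6-(prop-1-en-2-yl)cyclohexyl]propanal oxime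
Product: 9 (4R,5R,10R)-tricyclic isoxazoline ketone: 9-oxo trans-decalin with a 2-isoxazoline C3=N–O–C18H2 fused on C3–C4 and the C4 methyl axial, via nitrile oxide 8 (not isolated)
Conditions: aq. NaOCl (1.5 equiv), Et3N (0.1 equiv), CH2Cl2 (0.01 M), 0 °C → rt, slow addition
Reagents that add atoms: none
Why: Hypochlorite chlorinates the aldoxime at carbon and base removes HCl to give nitrile oxide 8, which adds in a concerted [3+2] fashion across the C4=C18 bond of the isopropenyl group. The closest known reaction type is the intramolecular nitrile oxide–olefin cycloaddition giving ring-fused 2-isoxazolines. Ring A closes as a six-membered carbocycle through C3–C4, because the four-atom tether (C2, C1, C10, C5) lets the dipole carbon reach only the proximal alkene carbon; bonding to C18 would need a bridged seven-membered ring. The isoxazoline closes as the five-membered ring through O–C18 in the same event. The only new stereocentre is C4: in a chair-like forming ring A, with C1 and C4 both equatorial on ring B as fixed in step 1, C18 must lie near the plane of the C3–N–O dipole and ends equatorial. The methyl is therefore axial and cis to the C10 methyl, and the opposite epimer would need a boat-like ring A. Regioselectivity is secured by the tether, facial selectivity by the chair and the preset C5/C10 centres, and selectivity over dimerisation to the furoxan by high dilution and slow generation of the dipole.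

Step 5
Reactants: 9 (4R,5R,10R)-tricyclic isoxazoline ketone
Product: 11 (4R,5R,10R)-C9 enol triflate (C8=C9) of the tricyclic isoxazoline, via potassium enolate 10 (not isolated)
Conditions: KN(SiMe3)2 (1.1 equiv), THF, −78 °C; then PhNTf2 (1.2 equiv), −78 → 0 °C
Reagents that add atoms: N-phenylbis(trifluoromethanesulfonimide), O=S(=O)(N(c1ccccc1)S(=O)(=O)C(F)(F)F)C(F)(F)F
Why: Kinetic enolate formation and O-triflation; C8 is the only enolisable position of the ketone. The isoxazoline has no hydrogen on C4 and cannot ring-open, and its C2 hydrogens are less acidic than the ketone α-hydrogens.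

Step 6
Reactants: 11 (4R,5R,10R)-C9 enol triflate; 12 2-(2-bromoethyl)-2-methyl-1,3-dioxolane
Product: 14 (4R,5S,10R)-C8=C9 alkene carrying at C9 the chain C11H2–C12H2–C13(CH3) as its ethylene ketal with the isoxazoline intact, via alkylzinc bromide 13 (not isolated)
Conditions: 12 (1.5 equiv), Zn dust, I2 (5 mol %), DMA, 70 °C; then 11, PdCl2(dppf) (5 mol %), LiCl, THF, 60 °C
Reagents that add atoms: 2-(2-bromoethyl)-2-methyl-1,3-dioxolane (12), CC1(CCBr)OCCO1
Why: Negishi cross-coupling of an alkylzinc halide with an alkenyl triflate; zinc inserts into the primary bromide and the γ-ketal is tolerated. Coupling at alkenyl triflates flanked by a quaternary carbon is established, and the isoxazoline is inert to the zinc reagent and to zerovalent palladium.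

Step 7
Reactants: 14 (4R,5S,10R)-isoxazoline alkene ketal
Product: 15 (4S,5S,10R)-18-hydroxy-3-oxo compound (β-hydroxy ketone) with C8=C9 and the C13 ketal unchanged
Conditions: Mo(CO)6 (1.0 equiv), MeCN/H2O 10:1, 80 °C
Reagents that add atoms: water, O
Why: Reductive N–O cleavage of a 2-isoxazoline by zerovalent molybdenum; the β-hydroxy imine formed hydrolyses in the wet medium to the β-hydroxy ketone. C4 is quaternary, so neither dehydration nor epimerisation is possible, and the neutral conditions spare the trisubstituted alkene and the ketal.

Step 8
Reactants: 15 (4S,5S,10R)-β-hydroxy ketone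
Product: 16 (3R,4S,5S,10R)-3,18-diol with equatorial C3 hydroxyl
Conditions: NaBH4, MeOH/CH2Cl2, −20 → 0 °C
Reagents that add atoms: none
Why: Borohydride reduction of a cyclohexanone; hydride adds along the axial trajectory on the face away from the axial C4 and C10 methyl groups, giving the equatorial alcohol (3R), as is usual for 4,4-disubstituted 3-oxo terpenoids. C3 is the only carbonyl present, and the low temperature should keep retro-aldol loss of formaldehyde from competing.

Step 9
Reactants: 16 (3R,4S,5S,10R)-3,18-diol
Product: 17 (3R,4S,5S,10R)-3,18-O-di-tert-butylsilylene derivative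
Conditions: t-Bu2Si(OTf)2 (1.1 equiv), 2,6-lutidine, CH2Cl2, 0 °C
Reagents that add atoms: di-tert-butylsilyl bis(trifluoromethanesulfonate), CC(C)(C)[Si](OS(=O)(=O)C(F)(F)F)(OS(=O)(=O)C(F)(F)F)C(C)(C)C
Why: Cyclic silylene formation from a 1,3-diol, giving a six-membered dioxasilinane of the kind formed by the 4,6-diols of pyranosides. The group should withstand the borane, ylide, mild-acid and hydride steps that follow and is removed by fluoride.

Step 10
Reactants: 17 (3R,4S,5S,10R)-silylene alkene ketal
Product: 19 (3R,4S,5S,8S,9S,10R)-8-ol with H9 and the C8 hydroxyl cis, via alkylborane 18 (not isolated)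
Conditions: BH3·THF (3 equiv), THF, 0 °C → rt; then NaBO3·4H2O, THF/H2O, rt
Reagents that add atoms: sodium perborate (NaBO3·4H2O, peroxoborate dimer), [Na+].[Na+].O[B-]1(O)OO[B-](O)(O)OO1
Why: Hydroboration–oxidation; boron adds to the less substituted C8 and hydrogen to C9, syn and from the face opposite the axial C10 methyl. This puts the side chain equatorial, and perborate oxidises the C–B bond with retention under conditions mild enough for the silylene.

Step 11
Reactants: 19 (3R,4S,5S,8S,9S,10R)-8-ol
Product: 20 (3R,4S,5S,9S,10R)-8-ketone
Conditions: Dess–Martin periodinane (1.5 equiv), NaHCO3, CH2Cl2, rt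
Reagents that add atoms: none
Why: Dess–Martin oxidation of a secondary alcohol under buffered conditions. C9 becomes α to the ketone, but its equatorial side chain is the thermodynamic arrangement, so any C9 epimer from step 10 can be equilibrated (DBU) to the same ketone.

Step 12
Reactants: 20 (3R,4S,5S,9S,10R)-8-ketone
Product: 21 (3R,4S,5S,9R,10S)-8(17)-ene (exocyclic methylene) with silylene and ketal intact
Conditions: Ph3PCH3Br (3.0 equiv), KOt-Bu (2.8 equiv), toluene, rt → 80 °C
Reagents that add atoms: methyltriphenylphosphonium bromide, [Br-].C[P+](c1ccccc1)(c1ccccc1)c1ccccc1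
Why: Wittig methylenation of a hindered cyclohexanone, the standard way to the 8(17)-alkene of labdanes. The ylide is kept in slight excess over base so that no free alkoxide attacks silicon, and C9 stays in its equatorial configuration.

Step 13
Reactants: 21 (3R,4S,5S,9R,10S)-8(17)-ene ketal
Product: 22 (3R,4S,5S,9R,10S)-methyl ketone (C13=O, C16 methyl) with the 3,18-silylene intact
Conditions: PPTS (0.2 equiv), acetone/H2O 10:1, 50 °C
Reagents that add atoms: water, O
Why: Acid-catalysed ketal hydrolysis, driven by exchange with acetone. PPTS is too weak to move the exocyclic alkene into the ring or to cleave the di-tert-butylsilylene.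

Step 14
Reactants: 22 (3R,4S,5S,9R,10S)-methyl ketone; 23 diethyl [2-(methoxy(methyl)amino)-2-oxoethyl]phosphonate
Product: 24 (13E)-N-methoxy-N-methyl amide of the C15 acid (conjugated Weinreb amide) with the 3,18-silylene intact
Conditions: 23 (2.0 equiv), NaH (1.9 equiv), THF, 0 → 50 °C
Reagents that add atoms: diethyl [2-(methoxy(methyl)amino)-2-oxoethyl]phosphonate (23), CCOP(=O)(CC(=O)N(C)OC)OCC
Why: Horner–Wadsworth–Emmons olefination of a methyl ketone. Reversible addition places the amide trans to the longer C12 chain, so the E isomer should predominate and the minor Z isomer is removed by chromatography.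

Step 15
Reactants: 24 (13E)-Weinreb amide
Product: 25 (13E)-15-al (conjugated aldehyde) with the 3,18-silylene intact
Conditions: i-Bu2AlH (1.5 equiv), THF, −78 °C; then aq. KNaC4H4O6
Reagents that add atoms: none
Why: Reduction of a Weinreb amide by i-Bu2AlH stops at the aldehyde, because the chelated tetrahedral intermediate survives until work-up. The alkene geometry is retained and the silylene is inert at this temperature.

Step 16
Reactants: 25 (13E)-15-al silylene
Product: 26 (3R,4S,5S,9R,10S)-3,18-dihydroxylabda-8(17),13E-dien-15-al
Conditions: HF·pyridine, pyridine, THF, 0 °C → rt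
Reagents that add atoms: none
Why: Fluoride cleavage of the silylene; buffered HF·pyridine should leave the enal and the exocyclic alkene unchanged.

Step 17
Reactants: 26 (3R,4S,5S,9R,10S)-3,18-dihydroxylabda-8(17),13E-dien-15-al; 27 tigloyl chloride, (E)-2-methylbut-2-enoyl chloride
Product: 28 (3R,4S,5S,9R,10S)-3-hydroxy-15-oxolabda-8(17),13E-dien-18-yl (E)-2-methylbut-2-enoate
Conditions: 27 (1.1 equiv), pyridine, CH2Cl2, −20 → 0 °C
Reagents that add atoms: tigloyl chloride (27), C/C=C(\C)C(=O)Cl
Why: Site-selective acylation; the primary C18 hydroxyl should react well before the secondary C3 hydroxyl, which is flanked by quaternary C4. The aldehyde cannot be acylated, and the tiglate is the stable E isomer, so its geometry is not at risk.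

Step 18
Reactants: 28 (3R,4S,5S,9R,10S)-3-hydroxy-15-oxo 18-tiglate
Product: 29 (3R,4S,5S,9R,10S)-3-acetoxy-15-oxolabda-8(17),13E-dien-18-yl (E)-2-methylbut-2-enoate
Conditions: Ac2O (3 equiv), DMAP (5 mol %), pyridine, CH2Cl2, 0 °C → rt
Reagents that add atoms: acetic anhydride, CC(=O)OC(C)=O
Why: DMAP-catalysed acetylation of the remaining hindered secondary alcohol; the configuration at C3 is not affected.

Step 19
Reactants: 29 (3R,4S,5S,9R,10S)-3-acetoxy-15-oxo 18-tiglate
Product: 30 (3R,4S,5S,9R,10S)-3-acetoxy-15-hydroxylabda-8(17),13E-dien-18-yl (E)-2-methylbut-2-enoate (CNP0148037.1)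
Conditions: NaBH4, CeCl3·7H2O, MeOH, −40 °C
Reagents that add atoms: none
Why: Luche reduction; cerium-activated borohydride reduces the conjugated aldehyde by 1,2-addition within minutes at low temperature. The acetate, the tiglate and both alkenes should be untouched, so the E-allylic alcohol of the target results.

## Compound list

1 | 2-methylcyclohex-2-en-1-one | CC1=CCCCC1=O | starting material
2 | isopropenylmagnesium bromide | C=C(C)[Mg]Br | starting material
3 | allyl bromide | C=CCBr | starting material
4 | bromomagnesium (R)-2-methyl-3-(prop-1-en-2-yl)cyclohex-1-en-1-olate | CC1=C(O[Mg]Br)CCC[C@@H]1C(C)=C | intermediate (not isolated)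
5 | (2R,3R)-2-methyl-3-(prop-1-en-2-yl)-2-(prop-2-en-1-yl)cyclohexan-1-one | O=C1CCC[C@H](C(C)=C)[C@@]1(C)CC=C | intermediate
6 | 3-[(1R,6R)-1-methyl-2-oxo-6-(prop-1-en-2-yl)cyclohexyl]propanal | O=C1CCC[C@H](C(C)=C)[C@@]1(C)CCC=O | intermediate
7 | (E)-3-[(1R,6R)-1-methyl-2-oxo-6-(prop-1-en-2-yl)cyclohexyl]propanal oxime | O=C1CCC[C@H](C(C)=C)[C@@]1(C)CC/C=N/O | intermediate (key-step precursor)
8 | 3-[(1R,6R)-1-methyl-2-oxo-6-(prop-1-en-2-yl)cyclohexyl]propanenitrile oxide | O=C1CCC[C@H](C(C)=C)[C@@]1(C)CCC#[N+][O-] | intermediate (not isolated)
9 | (4R,5R,10R)-tricyclic isoxazoline ketone (9-oxo trans-decalin, isoxazoline C3=N–O–C18 fused on C3–C4, C4 methyl axial) | O=C1CCC[C@H]2[C@@]1(C)CCC1=NOC[C@@]12C | intermediate (key-step product)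
10 | potassium C8=C9 enolate of 9 | [K+].[O-]C1=CCC[C@H]2[C@@]1(C)CCC1=NOC[C@@]12C | intermediate (not isolated)
11 | (4R,5R,10R)-C9 enol triflate of 9 | O=S(=O)(OC1=CCC[C@H]2[C@@]1(C)CCC1=NOC[C@@]12C)C(F)(F)F | intermediate
12 | 2-(2-bromoethyl)-2-methyl-1,3-dioxolane | CC1(CCBr)OCCO1 | starting material
13 | [2-(2-methyl-1,3-dioxolan-2-yl)ethyl]zinc bromide | CC1(CC[Zn]Br)OCCO1 | intermediate (not isolated)
14 | (4R,5S,10R)-C8=C9 alkene with the C11–C13 ketal chain on C9, isoxazoline intact | CC1(CCC2=CCC[C@H]3[C@@]2(C)CCC2=NOC[C@@]23C)OCCO1 | intermediate
15 | (4S,5S,10R)-18-hydroxy-3-oxo compound (C8=C9, C13 ketal) | CC1(CCC2=CCC[C@H]3[C@@]2(C)CCC(=O)[C@]3(C)CO)OCCO1 | intermediate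
16 | (3R,4S,5S,10R)-3,18-diol (C8=C9, C13 ketal) | CC1(CCC2=CCC[C@H]3[C@@]2(C)CC[C@@H](O)[C@]3(C)CO)OCCO1 | intermediate
17 | (3R,4S,5S,10R)-3,18-O-di-tert-butylsilylene derivative of 16 | CC1(CCC2=CCC[C@H]3[C@@]2(C)CC[C@H]2O[Si](C(C)(C)C)(C(C)(C)C)OC[C@@]23C)OCCO1 | intermediate
18 | (3R,4S,5S,8S,9R,10S)-C8 alkylborane (BH2 on C8, H on C9, cis) | CC1(CC[C@@H]2[C@@H](B)CC[C@H]3[C@@]2(C)CC[C@H]2O[Si](C(C)(C)C)(C(C)(C)C)OC[C@@]23C)OCCO1 | intermediate (not isolated)
19 | (3R,4S,5S,8S,9S,10R)-8-ol (silylene, C13 ketal) | CC1(CC[C@@H]2[C@@H](O)CC[C@H]3[C@@]2(C)CC[C@H]2O[Si](C(C)(C)C)(C(C)(C)C)OC[C@@]23C)OCCO1 | intermediate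
20 | (3R,4S,5S,9S,10R)-8-ketone (silylene, C13 ketal) | CC1(CC[C@@H]2C(=O)CC[C@H]3[C@@]2(C)CC[C@H]2O[Si](C(C)(C)C)(C(C)(C)C)OC[C@@]23C)OCCO1 | intermediate
21 | (3R,4S,5S,9R,10S)-8(17)-ene (silylene, C13 ketal) | CC1(CC[C@@H]2C(=C)CC[C@H]3[C@@]2(C)CC[C@H]2O[Si](C(C)(C)C)(C(C)(C)C)OC[C@@]23C)OCCO1 | intermediate
22 | (3R,4S,5S,9R,10S)-13-oxo methyl ketone (8(17)-ene, silylene) | CC(=O)CC[C@@H]1C(=C)CC[C@H]2[C@@]1(C)CC[C@H]1O[Si](C(C)(C)C)(C(C)(C)C)OC[C@@]12C | intermediate
23 | diethyl [2-(methoxy(methyl)amino)-2-oxoethyl]phosphonate | CCOP(=O)(CC(=O)N(C)OC)OCC | starting material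
24 | (13E)-N-methoxy-N-methyl labda-8(17),13-dien-15-amide, 3,18-O-di-tert-butylsilylene | CON(C)C(=O)/C=C(\C)CC[C@@H]1C(=C)CC[C@H]2[C@@]1(C)CC[C@H]1O[Si](C(C)(C)C)(C(C)(C)C)OC[C@@]12C | intermediate
25 | (13E)-labda-8(17),13-dien-15-al, 3,18-O-di-tert-butylsilylene | O=C/C=C(\C)CC[C@@H]1C(=C)CC[C@H]2[C@@]1(C)CC[C@H]1O[Si](C(C)(C)C)(C(C)(C)C)OC[C@@]12C | intermediate
26 | (3R,4S,5S,9R,10S)-3,18-dihydroxylabda-8(17),13E-dien-15-al | O=C/C=C(\C)CC[C@@H]1C(=C)CC[C@H]2[C@@]1(C)CC[C@@H](O)[C@]2(C)CO | intermediate
27 | tigloyl chloride, (E)-2-methylbut-2-enoyl chloride | C/C=C(\C)C(=O)Cl | starting material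
28 | (3R,4S,5S,9R,10S)-3-hydroxy-15-oxolabda-8(17),13E-dien-18-yl (E)-2-methylbut-2-enoate | O=C/C=C(\C)CC[C@@H]1C(=C)CC[C@H]2[C@@]1(C)CC[C@@H](O)[C@]2(C)COC(=O)/C(C)=C/C | intermediate
29 | (3R,4S,5S,9R,10S)-3-acetoxy-15-oxolabda-8(17),13E-dien-18-yl (E)-2-methylbut-2-enoate | O=C/C=C(\C)CC[C@@H]1C(=C)CC[C@H]2[C@@]1(C)CC[C@@H](OC(C)=O)[C@]2(C)COC(=O)/C(C)=C/C | intermediate
30 | (3R,4S,5S,9R,10S)-3-acetoxy-15-hydroxylabda-8(17),13E-dien-18-yl (E)-2-methylbut-2-enoate (CNP0148037.1) | C=C1CC[C@H]2[C@@](C)(CC[C@@H](OC(C)=O)[C@]2(C)COC(=O)/C(C)=C/C)[C@@H]1CC/C(C)=C/CO | target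

## Step count and least certain steps

Total step count: 19. Longest linear sequence: 19 steps from 1; compounds 2, 3, 12, 23 and 27 are commercial and enter directly.

Step 1. An alkenyl Grignard reagent on an α-substituted enone is a demanding pairing, so enantiofacial discrimination may be insufficient; the magnesium enolate may also be C-allylated incompletely. Fallback: from 1, the same addition–allylation is run with CuBr·SMe2 alone, which should give the trans ketone as a racemate, that is 5 together with its mirror image, the (2S,3S) ketone F1. The enantiomers are separated by preparative chromatography on a chiral stationary phase, and the route is rejoined at 5.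

Step 2. The oxidation may be slow or may partly follow the Markovnikov course, and divalent palladium may engage the isopropenyl group (alkene migration or allylic activation). Fallback: from 5, hydroboration with catecholborane catalysed by RhCl(PPh3)3 is selective for the monosubstituted alkene and leaves ketones alone. Work-up with NaBO3·4H2O should give the primary alcohol, hydroxy ketone F2, and Dess–Martin oxidation of F2 returns to 6.

Step 4 (key step). Dimerisation of the nitrile oxide to a furoxan may outrun a slow cycloaddition onto the hindered 1,1-disubstituted alkene, and a boat-like transition state may erode the facial selectivity at C4. Fallback by silyl nitronate cycloaddition, a dipole that does not dimerise: from 5, hydroxy ketone F2 is made as above and converted with I2, PPh3 and imidazole into the iodide F3. Displacement with NaNO2 in DMF gives the nitro compound F4. Me3SiCl and Et3N in toluene turn F4 into its silyl nitronate, which should cycloadd across the isopropenyl group to the N-silyloxy isoxazolidine F5. Catalytic TsOH then eliminates the silanol and the route is rejoined at 9.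

Step 6. Oxidative addition and transmetalation at a triflate beside quaternary C10 may be slow, so protodemetalation of the zinc reagent or reduction of the triflate may take over. Fallback by B-alkyl Suzuki–Miyaura coupling, which uses a different nucleophile made in a different way: commercial 2-methyl-2-vinyl-1,3-dioxolane (C=CC1(C)OCCO1) is hydroborated with 9-BBN to the alkylborane F6. F6 is coupled with 11 using PdCl2(dppf) and aqueous K3PO4 in THF/DMF, and the route is rejoined at 14.

Step 17. Discrimination between O18 and O3 may be incomplete, leading to bis-acylation or to acyl transfer within the 1,3-diol. Fallback by tin activation: from 26, heating with Bu2SnO in toluene with removal of water gives the dibutylstannylene acetal F7. Acylation of F7 with 27 at 0 °C is directed to the primary oxygen, and the route is rejoined at 28.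

## Further compounds

F1 | step 1 | (2S,3S)-2-methyl-3-(prop-1-en-2-yl)-2-(prop-2-en-1-yl)cyclohexan-1-one (enantiomer of 5) | O=C1CCC[C@@H](C(C)=C)[C@]1(C)CC=C
F2 | step 2 | (2R,3R)-2-(3-hydroxypropyl)-2-methyl-3-(prop-1-en-2-yl)cyclohexan-1-one | O=C1CCC[C@H](C(C)=C)[C@@]1(C)CCCO
F3 | step 4 | (2R,3R)-2-(3-iodopropyl)-2-methyl-3-(prop-1-en-2-yl)cyclohexan-1-one | O=C1CCC[C@H](C(C)=C)[C@@]1(C)CCCI
F4 | step 4 | (2R,3R)-2-methyl-2-(3-nitropropyl)-3-(prop-1-en-2-yl)cyclohexan-1-one | O=C1CCC[C@H](C(C)=C)[C@@]1(C)CCC[N+](=O)[O-]
F5 | step 4 | N-(trimethylsilyloxy)isoxazolidine corresponding to 9 (C3 configuration not defined) | O=C1CCC[C@H]2[C@@]1(C)CCC1N(O[Si](C)(C)C)OC[C@@]12C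
F6 | step 6 | 9-[2-(2-methyl-1,3-dioxolan-2-yl)ethyl]-9-borabicyclo[3.3.1]nonane | CC1(CCB2C3CCCC2CCC3)OCCO1
F7 | step 17 | 3,18-O-dibutylstannylene acetal of 26 | O=C/C=C(\C)CC[C@@H]1C(=C)CC[C@H]2[C@@]1(C)CC[C@H]1O[Sn](CCCC)(CCCC)OC[C@@]12C
A1 | alternative 1 | trans-fused octalin cycloadduct (C8 triisopropylsilyloxy, C9 methyl ester, C3 TBS ether, C18 PMB ether) | CC(C)[Si](C(C)C)(C(C)C)O[C@@H]1C=C[C@H]2[C@@](C)(CC[C@@H](O[Si](C)(C)C(C)(C)C)[C@]2(C)COCc2ccc(OC)cc2)[C@@H]1C(=O)OC
A2 | alternative 1 | open-chain triene: (E)-3-methyl-2-enoate tethered through C1–C4 to an (E,E)-1-triisopropylsilyloxy diene | COC(=O)/C=C(\C)CC[C@@H](O[Si](C)(C)C(C)(C)C)[C@](C)(COCc1ccc(OC)cc1)/C=C/C=C/O[Si](C(C)C)(C(C)C)C(C)C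
A3 | alternative 2 | O3–Si–C18 oxasilolane of the C8-ketal, C12-silyloxy core | O1CCOC12CC[C@H]3[C@@](C)(CC[C@@H](O[Si]4(CC)CC)[C@]3(C)C4)[C@@H]2CCO[Si](C)(C)C(C)(C)C
A4 | alternative 2 | O3 diethylhydrosilyl ether of the 19-deoxy (4,4-dimethyl) C8-ketal core | O1CCOC12CC[C@H]3[C@@](C)(CC[C@@H](O[SiH](CC)CC)C3(C)C)[C@@H]2CCO[Si](C)(C)C(C)(C)C
A5 | alternative 3 | trans-decalin with C20 dimethyl acetal, 3,18-acetonide, 8(17)-ene and C15 TBS ether | C=C1CC[C@H]2[C@@](C(OC)OC)(CC[C@@H](O3)[C@]2(C)COC3(C)C)[C@@H]1CC/C(C)=C/CO[Si](C)(C)C(C)(C)C
A6 | alternative 3 | ring-A acetonide with exocyclic C10 methyl enol ether (geometry not defined) and a C5 chain holding the Z-allylsilane and the E-allylic TBS ether | COC=C1CC[C@H]2OC(C)(C)OC[C@]2(C)[C@H]1CC/C(C[Si](C)(C)C)=C/CC/C(C)=C/CO[Si](C)(C)C(C)(C)C
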